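The substrate cannot have run out in the autumn run, for 13.1 % of the charge still stands there at 12.0 h, so the stop has to be read from what remains.

| setting | spring | winter | autumn | flask |
|---|---|---|---|---|
| substrate | 15 mM (fed, over 25 min) | 34 mM (fed, over 25 min) | 23 mM (fed, over 25 min) | 23 mM (fed, over 25 min) |
| gas | 2.6 mM (held) | 2.6 mM (held) | 2.6 mM (held) | 2.6 mM (held) |
| free catalyst | 2.3 mM | 2.3 mM | 2.3 mM | 2.3 mM |
| impurity | 0.97 mM | 0.97 mM | 0.48 mM | 0.97 mM |
| remark | run made earlier | run made earlier | run made earlier |  |
| time |  |  |  | 20 h |

| run | time / h | substrate / % | target / % | isomer of the product / % |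
|---|---|---|---|---|
| spring | 0.667 | 16.5 | 58.6 | 25.2 |
| spring | 2.00 | 13.4 | 53.9 | 32.2 |
| spring | 3.00 | 13.9 | 54.7 | 32.3 |
| spring | 5.00 | 13.8 | 54.4 | 31.9 |
| spring | 8.00 | 13.6 | 54.1 | 32.4 |
| spring | 10.0 | 13.5 | 53.5 | 32.2 |
| spring | 12.0 | 14.1 | 53.3 | 32.7 |
| winter | 0.667 | 29.1 | 50.7 | 21.5 |
| winter | 2.00 | 13.1 | 54.7 | 31.2 |
| winter | 3.00 | 14.4 | 54.5 | 31.8 |
| winter | 5.00 | 13.6 | 55.2 | 32.0 |
| winter | 8.00 | 14.2 | 53.3 | 32.5 |
| winter | 10.0 | 12.8 | 54.0 | 31.9 |
| winter | 12.0 | 13.4 | 53.9 | 32.8 |
| autumn | 1.00 | 14.9 | 55.6 | 28.1 |
| autumn | 3.00 | 13.6 | 53.6 | 31.9 |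
| autumn | 6.00 | 13.5 | 53.7 | 32.9 |
| autumn | 8.00 | 13.6 | 54.0 | 31.7 |
| autumn | 12.0 | 13.1 | 55.1 | 31.5 |

(scatter of a reading: 0.5 percentage points)

- at the start none of the gas is in solution
- the reaction counts as stopped when no species that holds the substrate changes by six tenths of a point or more over the second half of the time

- at 20 h, what has stopped the reaction, if anything has (all of the substrate has reacted / it is still moving / no working catalyst is left / forward and back rates have come level)
- share of the substrate used up at 20 h
- target at 20 h, in percent of the substrate charged
- isomer of the product at 20 h, in percent of the substrate charged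

Over the autumn readings from 3.00 h on, substrate divided by the sum of substrate, target and isomer of the product comes to 13.5 %. The flask looks nearly the same as the autumn run, with equal substrate and free catalyst but twice the impurity. That impurity is the one held in the spring and winter runs, whose readings from 3.00 h on give 13.8 % and 13.7 %, although the winter charge is 2.27 times the spring charge. Because these values spread by less than the 0.5 percentage points of one reading, the reckoning here treats the stop as a balance of pseudo-first-order steps with the gas held, in which forward and back rates compare shares of the charge and the charge cancels. The flask and the autumn run should therefore end alike, at the mean of the three, 13.7 %, the fraction left at balance, which puts the flask at 86.3 % used up.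

The forecast says that forward and back rates have come level, with 86.4 % used up, 54.1 % target and 32.1 % isomer of the product, on the ground of “a true equilibrium among first-order isomers”.

In the flask forward and back rates have come level, with 86.1 % used up, 54.1 % target and 32.1 % isomer of the product.

    free catalyst + impurity → spent catalyst (k = 2300 L mol⁻¹ min⁻¹)
    substrate + reagent ⇌ isomer of the product (K = 890 L mol⁻¹, k = 30.0 L mol⁻¹ min⁻¹)
    target + free catalyst ⇌ isomer of the product + free catalyst, rate k3*[free catalyst]*[target] forward; the back reaction follows from the equilibrium constant (k = 0.570 L mol⁻¹ min⁻¹)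
    substrate + reagent ⇌ target (K = 1500 L mol⁻¹, k = 120 L mol⁻¹ min⁻¹)
    gas ⇌ reagent, rate k5*(csat - [reagent]) (kL = 0.360 min⁻¹)

The fraction left in the flask is 13.9 %, against 13.7 % from the readings. With reagent at 2.60 mM, the two equilibrium constants put it at 13.9 %, an expression that contains neither the substrate charge nor the catalyst charge. The neighbour flask differs from the flask by its 9.2 mM of free catalyst and stands at 2.60 mM of reagent at 20.0 h, so the same fraction left gives it 86.1 % used up. It shows 86.1 % used up, with spent catalyst at 10.5 % of its charge against 42.2 % in the flask, and substrate at 14 %.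

The runs were computed for substances that don't exist; noise was put on by code.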